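**Plan**
1. Ring labels: O1, C2 (bears the catechol ring), C3 (bears CH2OH), C4 (carbinol carbon), C5 (ring CH2); C7′ is the benzylic CH2 on C4.
2. Retrosynthesis: C4–OH/C7′–H go back to a C4=C7′ arylidene (epoxide, hydrogenolysis) and C3–H to an enal; one cut through C7′–aryl, C3–C4 and O1–C2 then gives enal 3, propargyl alcohol 4 and aryl iodide 5; 3 comes from aldehyde 1.
3. Enabling feature: O1–C2(Ar)–C3–CH2OH is the oxa-Michael adduct of a cinnamaldehyde and C5–C4–C7′ is a propargyl unit, so an enamine at C3 can close the oxolane onto the alkyne (5-exo-dig) while palladium brings the dimethoxyphenyl group to the alkyne terminus C7′.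
4. Forward: Wittig enal; three-component formation of the oxolane O1–C2–C3–C4–C5 together with the C7′–aryl bond; dienol acetate; deconjugative reduction; directed epoxidation; hydrogenolysis.
5. Stereochemistry: C2 from the chiral amine catalyst; C3 from kinetic protonation anti to the C2 aryl group; C4 from hydroxyl-directed epoxidation on the face of the C3 CH2OH group.

Key step: step 2

Remark: the ring labels above are used in all Why lines. The descriptor at the aryl-bearing carbon reads R in 6, 7 and 10–14 and S in 8 and 9 only because the CIP rank of the neighbouring branch changes; the arrangement in space is the same throughout.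

**Step 1**
Reactants: 1 3,4-bis(benzyloxy)benzaldehyde; 2 (triphenylphosphoranylidene)acetaldehyde
Product: 3 (2E)-3-[3,4-bis(benzyloxy)phenyl]prop-2-enal
Conditions: toluene, 80 °C
Reagents that add atoms: none
Why: Wittig reaction; the formyl-stabilised ylide adds reversibly and collapses through the trans oxaphosphetane, so the (E)-enal should form.

**Step 2**
Reactants: 3 (2E)-3-[3,4-bis(benzyloxy)phenyl]prop-2-enal; 4 prop-2-yn-1-ol; 5 4-iodo-1,2-dimethoxybenzene
Product: 8 (2S)-2-[3,4-bis(benzyloxy)phenyl]-4-[(3,4-dimethoxyphenyl)methyl]-2,5-dihydrofuran-3-carbaldehyde, via oxa-Michael aldehyde 6 (not isolated), via arylidene aldehyde 7 (not isolated)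
Conditions: Pd(PPh3)4 (5 mol%), (R)-2-[diphenyl(trimethylsilyloxy)methyl]pyrrolidine (20 mol%), NaOAc, THF, 40 °C; then DBU (cat.), rt
Reagents that add atoms: none
Why: Proposed new method: the amine turns 3 into an iminium ion to which 4 adds reversibly at C2 (O1–C2 bond) to give the enamine of 6, zerovalent palladium inserts into the C–I bond of 5, the arylpalladium iodide (divalent palladium) binds the alkyne, the enamine carbon C3 attacks the inner alkyne carbon anti to the metal (C3–C4 bond) and reductive elimination from the alkenyl(aryl)palladium forms the C7′–aryl bond, releasing 7 after iminium hydrolysis. The closest known reaction types are the amine/palladium co-catalysed dynamic kinetic asymmetric oxa-Michael/carbocyclisation of enals with propargyl alcohol, in which the alkenylpalladium is protonated and not arylated, and the palladium-mediated three-component coupling of propargyl alkoxides, alkylidene malonates and aryl halides to 4-arylidene oxolanes. The oxolane ring closes in the 5-exo-dig mode. C2 is set by the catalyst: its diphenyl(silyloxy)methyl group shields one face of the iminium ion and of the enamine, the oxa-Michael step is reversible, and only the enamine of the (R) adduct has its alkyne tether on the open face, so the (R) centre is locked in the irreversible C–C bond formation; the C3 centre of 7 is erased when DBU moves the double bond into conjugation to give 8. The step needs arylative ring closure to outrun direct arylation of the terminal alkyne, Heck arylation of 3 and protonation of the alkenylpalladium, which the absence of copper and of strong base, the intramolecular enamine attack and the fast reductive elimination from a cis alkenyl(aryl)palladium should secure, and the three-atom O1–C5 tether enforces 5-exo over 6-endo attack.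

**Step 3**
Reactants: 8 (2S)-2-[3,4-bis(benzyloxy)phenyl]-4-[(3,4-dimethoxyphenyl)methyl]-2,5-dihydrofuran-3-carbaldehyde
Product: 9 (Z)-{(2S,4Z)-2-[3,4-bis(benzyloxy)phenyl]-4-[(3,4-dimethoxyphenyl)methylidene]oxolan-3-ylidene}methyl acetate
Conditions: Ac2O, Et3N, DMAP (cat.), toluene, 80 °C
Reagents that add atoms: acetic anhydride, CC(=O)OC(C)=O
Why: Dienol acetate formation; the base removes the benzylic γ-hydrogen at C7′ (the most acidic one, giving an aryl-conjugated dienolate), the dienolate is O-acetylated, C2 is untouched, and any unisomerised 7 would give the same diene.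

**Step 4**
Reactants: 9 (Z)-{(2S,4Z)-2-[3,4-bis(benzyloxy)phenyl]-4-[(3,4-dimethoxyphenyl)methylidene]oxolan-3-ylidene}methyl acetate
Product: 11 [(2R,3R,4Z)-2-[3,4-bis(benzyloxy)phenyl]-4-[(3,4-dimethoxyphenyl)methylidene]oxolan-3-yl]methanol, via cis aldehyde 10 (not isolated)
Conditions: NaBH4, EtOH–THF, 0 °C to rt
Reagents that add atoms: none
Why: Deconjugative reduction of a dienol acetate; ethoxide formed from NaBH4 cleaves the acetate, the dienolate is protonated kinetically at C3 from the face opposite the C2 aryl group to give the 2,3-cis aldehyde 10, and borohydride should reduce 10 before it can epimerise or reconjugate, so C3 is set by substrate control from C2.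

**Step 5**
Reactants: 11 [(2R,3R,4Z)-2-[3,4-bis(benzyloxy)phenyl]-4-[(3,4-dimethoxyphenyl)methylidene]oxolan-3-yl]methanol
Product: 12 [(2S,3R,6R,7R)-6-[3,4-bis(benzyloxy)phenyl]-2-(3,4-dimethoxyphenyl)-1,5-dioxaspiro[2.4]heptan-7-yl]methanol
Conditions: VO(acac)2 (5 mol%), t-BuOOH, 2,6-lutidine, CH2Cl2, 0 °C
Reagents that add atoms: tert-butyl hydroperoxide, CC(C)(C)OO
Why: Hydroxyl-directed epoxidation of a homoallylic alcohol; the vanadium alkoxide of the C3 CH2OH group carries the peroxide to the alkene face cis to that group, so the C4–O bond forms syn to CH2OH and aryl, while lutidine protects the acid-labile aryl epoxide.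

**Step 6**
Reactants: 12 [(2S,3R,6R,7R)-6-[3,4-bis(benzyloxy)phenyl]-2-(3,4-dimethoxyphenyl)-1,5-dioxaspiro[2.4]heptan-7-yl]methanol
Product: 14 (3R,4R,5R)-5-(3,4-dihydroxyphenyl)-3-[(3,4-dimethoxyphenyl)methyl]-4-(hydroxymethyl)oxolan-3-ol, via bis-benzyl diol 13 (not isolated)
Conditions: H2 (1 atm), 10% Pd/C, NaHCO3, EtOAc–EtOH, rt
Reagents that add atoms: none
Why: Hydrogenolysis; palladium cleaves the benzylic C7′–O bond of the epoxide, leaving the C4–O bond and its configuration as the tertiary alcohol of 13, and then removes both benzyl ethers, while the ring ether C2–O1, a secondary benzylic dialkyl ether, should survive under neutral conditions.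

**Compound list**
1 | 3,4-bis(benzyloxy)benzaldehyde | O=Cc1ccc(OCc2ccccc2)c(OCc2ccccc2)c1 | starting material
2 | (triphenylphosphoranylidene)acetaldehyde | O=CC=P(c1ccccc1)(c1ccccc1)c1ccccc1 | starting material
3 | (2E)-3-[3,4-bis(benzyloxy)phenyl]prop-2-enal | O=C/C=C/c1ccc(OCc2ccccc2)c(OCc2ccccc2)c1 | intermediate
4 | prop-2-yn-1-ol | C#CCO | starting material
5 | 4-iodo-1,2-dimethoxybenzene | COc1ccc(I)cc1OC | starting material
6 | (3R)-3-[3,4-bis(benzyloxy)phenyl]-3-(prop-2-yn-1-yloxy)propanal (reacts on as its enamine) | O=CC[C@@H](OCC#C)c1ccc(OCc2ccccc2)c(OCc2ccccc2)c1 | intermediate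
7 | (2R,3R,4Z)-2-[3,4-bis(benzyloxy)phenyl]-4-[(3,4-dimethoxyphenyl)methylidene]oxolane-3-carbaldehyde (2,3-trans) | O=C[C@H]1[C@H](c2ccc(OCc3ccccc3)c(OCc3ccccc3)c2)OC/C1=C\c4ccc(OC)c(OC)c4 | intermediate
8 | (2S)-2-[3,4-bis(benzyloxy)phenyl]-4-[(3,4-dimethoxyphenyl)methyl]-2,5-dihydrofuran-3-carbaldehyde | O=CC1=C(Cc2ccc(OC)c(OC)c2)CO[C@H]1c3ccc(OCc4ccccc4)c(OCc4ccccc4)c3 | intermediate
9 | (Z)-{(2S,4Z)-2-[3,4-bis(benzyloxy)phenyl]-4-[(3,4-dimethoxyphenyl)methylidene]oxolan-3-ylidene}methyl acetate (enol acetate geometry is of no consequence) | CC(=O)O/C=C1/C(=C/c2ccc(OC)c(OC)c2)CO[C@H]1c3ccc(OCc4ccccc4)c(OCc4ccccc4)c3 | intermediate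
10 | (2R,3S,4Z)-2-[3,4-bis(benzyloxy)phenyl]-4-[(3,4-dimethoxyphenyl)methylidene]oxolane-3-carbaldehyde (2,3-cis) | O=C[C@@H]1[C@H](c2ccc(OCc3ccccc3)c(OCc3ccccc3)c2)OC/C1=C\c4ccc(OC)c(OC)c4 | intermediate
11 | [(2R,3R,4Z)-2-[3,4-bis(benzyloxy)phenyl]-4-[(3,4-dimethoxyphenyl)methylidene]oxolan-3-yl]methanol (aryl and CH2OH cis) | OC[C@@H]1[C@H](c2ccc(OCc3ccccc3)c(OCc3ccccc3)c2)OC/C1=C\c4ccc(OC)c(OC)c4 | intermediate
12 | [(2S,3R,6R,7R)-6-[3,4-bis(benzyloxy)phenyl]-2-(3,4-dimethoxyphenyl)-1,5-dioxaspiro[2.4]heptan-7-yl]methanol (epoxide oxygen cis to CH2OH and aryl) | OC[C@@H]1[C@H](c2ccc(OCc3ccccc3)c(OCc3ccccc3)c2)OC[C@]12O[C@H]2c4ccc(OC)c(OC)c4 | intermediate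
13 | (3R,4R,5R)-5-[3,4-bis(benzyloxy)phenyl]-3-[(3,4-dimethoxyphenyl)methyl]-4-(hydroxymethyl)oxolan-3-ol | COc1ccc(C[C@]2(O)CO[C@@H](c3ccc(OCc4ccccc4)c(OCc4ccccc4)c3)[C@H]2CO)cc1OC | intermediate
14 | (3R,4R,5R)-5-(3,4-dihydroxyphenyl)-3-[(3,4-dimethoxyphenyl)methyl]-4-(hydroxymethyl)oxolan-3-ol | COc1ccc(C[C@]2(O)CO[C@@H](c3ccc(O)c(O)c3)[C@H]2CO)cc1OC | target

Total step count: 6. Longest linear sequence: 6 steps (1 to 14).

**Steps most likely to fail**

Step 2. The arylpalladium species may arylate the terminal alkyne directly, the alkenylpalladium may be protonated before aryl transfer, or the aryl-bearing metal may weaken the catalyst-controlled selection between the two oxa-Michael enantiomers. Fallback, setting out from 4, 5 and 3 and returning at 8: the aryl–carbon bond is made first by Sonogashira coupling of 4 and 5 (PdCl2(PPh3)2, CuI, Et3N, rt) to 3-(3,4-dimethoxyphenyl)prop-2-yn-1-ol F1. F1 and enal 3 then undergo the known two-component amine/palladium oxa-Michael/carbocyclisation (the same (R)-amine, PdCl2, THF), in which the alkenylpalladium is protonated, to (2R,3R,4E)-2-[3,4-bis(benzyloxy)phenyl]-4-[(3,4-dimethoxyphenyl)methylidene]oxolane-3-carbaldehyde F2 (not isolated). DBU isomerises F2 to 8.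

Step 4. Reprotonation of the dienolate at C7′ (reconjugation), epimerisation of the cis aldehyde before it is reduced, or γ-deprotonation at C5 in step 3 would lose the C3 centre. Fallback, setting out from 8 and returning at 13:
- 1,2-Reduction (NaBH4, CeCl3·7H2O, MeOH, 0 °C; Luche reduction) gives [(2S)-2-[3,4-bis(benzyloxy)phenyl]-4-[(3,4-dimethoxyphenyl)methyl]-2,5-dihydrofuran-3-yl]methanol F3.
- Sharpless asymmetric epoxidation (Ti(OiPr)4, L-(+)-diethyl tartrate, t-BuOOH, 4 Å MS, CH2Cl2, −20 °C), under reagent control on the face of the aryl group, gives [(1R,2S,5S)-2-[3,4-bis(benzyloxy)phenyl]-5-[(3,4-dimethoxyphenyl)methyl]-3,6-dioxabicyclo[3.1.0]hexan-1-yl]methanol F4.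
- Reductive epoxide opening with trivalent titanium (Cp2TiCl2, Zn, 1,4-cyclohexadiene, THF) should break the C3–O bond of the chelated epoxy alcohol and deliver a hydrogen atom to the C3 radical from the face opposite the aryl and titanoxy groups, giving 13.
- Step 6 then only removes the benzyl ethers.

Step 5. Epoxidation on the undirected face, or acid-promoted rearrangement of the electron-rich aryl epoxide, would lose the C4 centre. Fallback, setting out from 11 and returning at 13:
- Silylation ((HMe2Si)2NH, neat, rt) gives {[(2R,3R,4Z)-2-[3,4-bis(benzyloxy)phenyl]-4-[(3,4-dimethoxyphenyl)methylidene]oxolan-3-yl]methoxy}dimethylsilane F5.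
- Intramolecular 5-exo hydrosilylation (H2PtCl6 cat., THF, 60 °C) puts silicon on C4 cis to the tether and hydrogen on C7′, giving (1R,5R,6R)-6-[3,4-bis(benzyloxy)phenyl]-1-[(3,4-dimethoxyphenyl)methyl]-2,2-dimethyl-3,7-dioxa-2-silabicyclo[3.3.0]octane F6.
- Tamao oxidation (H2O2, KF, KHCO3, THF–MeOH) replaces C4–Si by C4–OH with retention, giving 13.
- Step 6 then only removes the benzyl ethers.

**Further compounds**
F1 | step 2 | 3-(3,4-dimethoxyphenyl)prop-2-yn-1-ol | COc1ccc(C#CCO)cc1OC
F2 | step 2 | (2R,3R,4E)-2-[3,4-bis(benzyloxy)phenyl]-4-[(3,4-dimethoxyphenyl)methylidene]oxolane-3-carbaldehyde | O=C[C@H]1[C@H](c2ccc(OCc3ccccc3)c(OCc3ccccc3)c2)OC/C1=C/c4ccc(OC)c(OC)c4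
F3 | step 4 | [(2S)-2-[3,4-bis(benzyloxy)phenyl]-4-[(3,4-dimethoxyphenyl)methyl]-2,5-dihydrofuran-3-yl]methanol | OCC1=C(Cc2ccc(OC)c(OC)c2)CO[C@H]1c3ccc(OCc4ccccc4)c(OCc4ccccc4)c3
F4 | step 4 | [(1R,2S,5S)-2-[3,4-bis(benzyloxy)phenyl]-5-[(3,4-dimethoxyphenyl)methyl]-3,6-dioxabicyclo[3.1.0]hexan-1-yl]methanol | OC[C@@]12[C@H](c3ccc(OCc4ccccc4)c(OCc4ccccc4)c3)OC[C@]1(Cc5ccc(OC)c(OC)c5)O2
F5 | step 5 | {[(2R,3R,4Z)-2-[3,4-bis(benzyloxy)phenyl]-4-[(3,4-dimethoxyphenyl)methylidene]oxolan-3-yl]methoxy}dimethylsilane | C[SiH](C)OC[C@@H]1[C@H](c2ccc(OCc3ccccc3)c(OCc3ccccc3)c2)OC/C1=C\c4ccc(OC)c(OC)c4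
F6 | step 5 | (1R,5R,6R)-6-[3,4-bis(benzyloxy)phenyl]-1-[(3,4-dimethoxyphenyl)methyl]-2,2-dimethyl-3,7-dioxa-2-silabicyclo[3.3.0]octane | C[Si]1(C)OC[C@@H]2[C@H](c3ccc(OCc4ccccc4)c(OCc4ccccc4)c3)OC[C@]12Cc5ccc(OC)c(OC)c5
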